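The route rests on cutting the aryl–CH2 bond between C6 of the phthalide benzene ring and the ester-bearing methylene. C6 lies between C5–OMe and C7–OH, on the symmetry axis of a 4-substituted 3,5-dimethoxybenzaldehyde, so a bromine can be placed there without any regiochemical choice; the methylene is α to the ester oxygen, so the complete rhizonate half can be delivered as an (acyloxymethyl)zinc nucleophile. One Negishi coupling joins this reagent to the (R)-3-propanoyloxy-6-bromophthalide and gives the full skeleton at the final oxidation level. The labile lactol centre is set beforehand by acylative dynamic kinetic resolution and unmasked last by a lipase.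

Key step: step 10

Remark: C3 is a lactol carbon that can epimerise by ring–chain tautomerism (2-formylbenzoic acid form); it is therefore carried as a configurationally stable (R)-acylal, released only in the last step under neutral aprotic conditions, and the free lactol is assumed to hold its configuration when isolated cold and neutral.

Phthalide numbering is used throughout: C1 = lactone carbonyl, C3 = acetal carbon.

Step 1
Reactants: 1 methyl 2,4-dihydroxy-3,6-dimethylbenzoate
Product: 2 methyl 2-hydroxy-4-methoxy-3,6-dimethylbenzoate
Conditions: MeI (1.1 equiv), K2CO3, acetone, reflux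
Reagents that add atoms: iodomethane, CI
Why: Williamson O-methylation, in which the 2-OH is hydrogen-bonded to the ester carbonyl and flanked by the 3-methyl group, so only the 4-OH should be alkylated.

Step 2
Reactants: 2 methyl 2-hydroxy-4-methoxy-3,6-dimethylbenzoate
Product: 3 2-hydroxy-4-methoxy-3,6-dimethylbenzoic acid (rhizonic acid)
Conditions: KOH, DMSO/H2O, 80 °C; then cold 1 M HCl
Reagents that add atoms: potassium hydroxide (supplies the carboxyl OH oxygen), [K+].[OH-]
Why: Saponification of the hindered salicylate ester by poorly solvated hydroxide in aqueous DMSO, with cold acidification to avoid decarboxylation of the electron-rich acid.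

Step 3
Reactants: 3 2-hydroxy-4-methoxy-3,6-dimethylbenzoic acid
Product: 4 chloromethyl 2-hydroxy-4-methoxy-3,6-dimethylbenzoate
Conditions: ClCH2OSO2Cl, NaHCO3, n-Bu4NHSO4 (cat.), CH2Cl2/H2O, 0 °C → rt
Reagents that add atoms: chloromethyl chlorosulfate, ClCOS(Cl)(=O)=O
Why: Phase-transfer O-alkylation of the carboxylate, which displaces chlorosulfate in preference to chloride (the standard chloromethyl ester synthesis); at bicarbonate pH the chelated phenol stays protonated and should not cyclise onto the chloromethyl group.

Step 4
Reactants: 4 chloromethyl 2-hydroxy-4-methoxy-3,6-dimethylbenzoate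
Product: 6 iodomethyl 4-methoxy-3,6-dimethyl-2-(trimethylsilyloxy)benzoate, via silylated chloromethyl ester 5 (not isolated)
Conditions: BSA, MeCN, 50 °C; then NaI, 25 °C, dark; evaporation, dry toluene, filtration (used crude)
Reagents that add atoms: N,O-bis(trimethylsilyl)acetamide, CC(=N[Si](C)(C)C)O[Si](C)(C)C; sodium iodide, [Na+].[I-]
Why: Transient O-silylation removes the acidic phenol proton that would quench the later C–Zn bond and blocks ring closure onto the halomethyl group, and the Finkelstein exchange is driven by precipitation of NaCl.

Step 5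
Reactants: 6 iodomethyl 4-methoxy-3,6-dimethyl-2-(trimethylsilyloxy)benzoate
Product: 7 {[4-methoxy-3,6-dimethyl-2-(trimethylsilyloxy)benzoyl]oxymethyl}zinc iodide (titrated THF solution, used directly)
Conditions: Zn dust (activated with BrCH2CH2Br and TMSCl), LiCl, THF, 15–25 °C
Reagents that add atoms: zinc, [Zn]
Why: LiCl-assisted oxidative insertion of zinc into the α-acyloxy C–I bond, the known preparation of (acyloxymethyl)zinc iodides as hydroxymethyl-anion equivalents; the reagent should be stable because the hindered aroate is a poor leaving group and its carbonyl chelates zinc.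

Step 6
Reactants: 8 4-bromo-3,5-dimethoxybenzaldehyde
Product: 9 4-bromo-2-iodo-3,5-dimethoxybenzaldehyde
Conditions: NIS (1.05 equiv), TFA, MeCN, 25 °C
Reagents that add atoms: N-iodosuccinimide, O=C1CCC(=O)N1I
Why: Electrophilic aromatic iodination, in which C2 and C6 are equivalent by symmetry and each is ortho to one methoxy and para to the other, so only one mono-iodide can form.

Step 7
Reactants: 9 4-bromo-2-iodo-3,5-dimethoxybenzaldehyde
Product: 11 rac-6-bromo-3-hydroxy-5,7-dimethoxy-2-benzofuran-1(3H)-one, via 3-bromo-6-formyl-2,4-dimethoxybenzoic acid 10 (not isolated)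
Conditions: CO (1 atm), Pd(OAc)2 (3 mol %), Xantphos, K2CO3, DMF/H2O, 60 °C; then 1 M HCl
Reagents that add atoms: carbon monoxide, [C-]#[O+]; water, O
Why: Pd-catalysed hydroxycarbonylation should select the C–I bond next to the formyl group over the C–Br bond shielded by two methoxy groups, and the 2-formylbenzoic acid closes to the lactol on acidification (ring–chain tautomerism), so C3 is formed racemic here.

Step 8
Reactants: 11 rac-6-bromo-3-hydroxy-5,7-dimethoxy-2-benzofuran-1(3H)-one
Product: 12 rac-6-bromo-3,7-dihydroxy-5-methoxy-2-benzofuran-1(3H)-one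
Conditions: BCl3 (2.5 equiv), CH2Cl2, −78 → 0 °C; then H2O
Reagents that add atoms: none
Why: Chelation-controlled Lewis-acid demethylation, in which boron bound to the lactone carbonyl forms a six-membered chelate with the C7 methoxy oxygen and cleaves only that ether, leaving C5–OMe and the aryl bromide intact.

Step 9
Reactants: 12 rac-6-bromo-3,7-dihydroxy-5-methoxy-2-benzofuran-1(3H)-one
Product: 13 (3R)-6-bromo-7-hydroxy-5-methoxy-1-oxo-1,3-dihydro-2-benzofuran-3-yl propanoate
Conditions: (EtCO)2O (1.1 equiv), HyperBTM (5 mol %, antipode chosen to give the (R)-ester), i-Pr2NEt, CHCl3, 0 °C; recrystallisation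
Reagents that add atoms: propanoic anhydride, CCC(=O)OC(=O)CC
Why: Acylative dynamic kinetic resolution of a 3-hydroxyphthalide, in which the amine base interconverts the lactol enantiomers through the ring-opened 2-formylbenzoate while the chiral acyl-isothiouronium acylates one of them faster, so the catalyst sets C3 as (R) in a configurationally stable acylal (sense to be confirmed by anomalous-dispersion X-ray on the bromide); the chelated, bromine-flanked C7 phenol should stay unacylated with about one equivalent of anhydride.

Step 10
Reactants: 7 {[4-methoxy-3,6-dimethyl-2-(trimethylsilyloxy)benzoyl]oxymethyl}zinc iodide; 13 (3R)-6-bromo-7-hydroxy-5-methoxy-1-oxo-1,3-dihydro-2-benzofuran-3-yl propanoate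
Product: 16 [(3R)-7-hydroxy-5-methoxy-1-oxo-3-(propanoyloxy)-1,3-dihydro-2-benzofuran-6-yl]methyl 2-hydroxy-4-methoxy-3,6-dimethylbenzoate, via silylated bromide 14 (not isolated), via bis-silylated coupling product 15 (not isolated)
Conditions: 13, BSA, THF, 40 °C; then Pd(OAc)2 (5 mol %), SPhos (10 mol %), 7 (1.5 equiv, slow addition), THF, 25 → 45 °C; then aq. citric acid, 0 °C
Reagents that add atoms: none
Why: Pd(0)/SPhos should insert into the only C–Br bond (C6) of 14, the acyloxymethyl group is then transferred from zinc to palladium, and reductive elimination forms the C6–CH2 bond, delivering the whole rhizonate half in one operation. The closest known reaction type is the Negishi sp2–sp3 cross-coupling of functionalised primary alkylzinc halides, here an (acyloxymethyl)zinc iodide, with hindered aryl bromides under biarylphosphine catalysis. No ring is closed and no stereocentre is formed; the (R)-acylal at C3 is remote from the reacting site, and the neutral, base-free medium near room temperature offers no path for its ionisation or for lactol opening. The selectivity needed is positional (C6 versus C4), and the substrate secures it because the bromine sits on the former symmetry axis between C5–OMe and C7–O, so no directing effect is relied on. Chemoselectivity over the lactone, the acylal and the hindered aroate rests on the low basicity and nucleophilicity of the organozinc; the reagent has no β-hydrogen, so β-hydride elimination is excluded, and the two silyl ethers keep phenol protons from destroying the C–Zn bond and the product from forming an o-quinone methide. Mild aqueous citric acid in the work-up should then remove both aryl silyl ethers without touching the acylal.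

Step 11
Reactants: 16 [(3R)-7-hydroxy-5-methoxy-1-oxo-3-(propanoyloxy)-1,3-dihydro-2-benzofuran-6-yl]methyl 2-hydroxy-4-methoxy-3,6-dimethylbenzoate
Product: 17 [(3R)-3,7-dihydroxy-5-methoxy-1-oxo-1,3-dihydro-2-benzofuran-6-yl]methyl 2-hydroxy-4-methoxy-3,6-dimethylbenzoate (target)
Conditions: immobilised Burkholderia cepacia lipase (Amano PS-IM), n-BuOH (5 equiv), MTBE, 30 °C; filtration, cold evaporation, crystallisation
Reagents that add atoms: none
Why: Lipase-catalysed transesterification (alcoholysis) cleaves the propanoyl C–O bond and releases the neutral lactol, so the C3–O bond is never broken and the (R) configuration is retained; the (R)-acylal is the expected fast-reacting enantiomer by the empirical size rule for lipase substrates (aryl as large, ring oxygen as medium substituent), and the hindered benzylic aroate is not a substrate.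

Compound list
1 | methyl 2,4-dihydroxy-3,6-dimethylbenzoate | COC(=O)c1c(C)cc(O)c(C)c1O | starting material
2 | methyl 2-hydroxy-4-methoxy-3,6-dimethylbenzoate | COC(=O)c1c(C)cc(OC)c(C)c1O | intermediate
3 | 2-hydroxy-4-methoxy-3,6-dimethylbenzoic acid | COc1cc(C)c(C(=O)O)c(O)c1C | intermediate
4 | chloromethyl 2-hydroxy-4-methoxy-3,6-dimethylbenzoate | COc1cc(C)c(C(=O)OCCl)c(O)c1C | intermediate
5 | chloromethyl 4-methoxy-3,6-dimethyl-2-(trimethylsilyloxy)benzoate | COc1cc(C)c(C(=O)OCCl)c(O[Si](C)(C)C)c1C | intermediate (not isolated)
6 | iodomethyl 4-methoxy-3,6-dimethyl-2-(trimethylsilyloxy)benzoate | COc1cc(C)c(C(=O)OCI)c(O[Si](C)(C)C)c1C | intermediate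
7 | {[4-methoxy-3,6-dimethyl-2-(trimethylsilyloxy)benzoyl]oxymethyl}zinc iodide | COc1cc(C)c(C(=O)OC[Zn]I)c(O[Si](C)(C)C)c1C | intermediate
8 | 4-bromo-3,5-dimethoxybenzaldehyde | COc1cc(C=O)cc(OC)c1Br | starting material
9 | 4-bromo-2-iodo-3,5-dimethoxybenzaldehyde | COc1cc(C=O)c(I)c(OC)c1Br | intermediate
10 | 3-bromo-6-formyl-2,4-dimethoxybenzoic acid | COc1cc(C=O)c(C(=O)O)c(OC)c1Br | intermediate (not isolated)
11 | rac-6-bromo-3-hydroxy-5,7-dimethoxy-2-benzofuran-1(3H)-one | COc1cc2C(O)OC(=O)c2c(OC)c1Br | intermediate
12 | rac-6-bromo-3,7-dihydroxy-5-methoxy-2-benzofuran-1(3H)-one | COc1cc2C(O)OC(=O)c2c(O)c1Br | intermediate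
13 | (3R)-6-bromo-7-hydroxy-5-methoxy-1-oxo-1,3-dihydro-2-benzofuran-3-yl propanoate | COc1cc2c(c(O)c1Br)C(=O)O[C@H]2OC(=O)CC | intermediate
14 | (3R)-6-bromo-5-methoxy-1-oxo-7-(trimethylsilyloxy)-1,3-dihydro-2-benzofuran-3-yl propanoate | COc1cc2c(c(O[Si](C)(C)C)c1Br)C(=O)O[C@H]2OC(=O)CC | intermediate (not isolated)
15 | [(3R)-5-methoxy-1-oxo-3-(propanoyloxy)-7-(trimethylsilyloxy)-1,3-dihydro-2-benzofuran-6-yl]methyl 4-methoxy-3,6-dimethyl-2-(trimethylsilyloxy)benzoate | COc1cc(C)c(C(=O)OCc2c(OC)cc3c(c2O[Si](C)(C)C)C(=O)O[C@H]3OC(=O)CC)c(O[Si](C)(C)C)c1C | intermediate (not isolated)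
16 | [(3R)-7-hydroxy-5-methoxy-1-oxo-3-(propanoyloxy)-1,3-dihydro-2-benzofuran-6-yl]methyl 2-hydroxy-4-methoxy-3,6-dimethylbenzoate | COc1cc(C)c(C(=O)OCc2c(OC)cc3c(c2O)C(=O)O[C@H]3OC(=O)CC)c(O)c1C | intermediate
17 | [(3R)-3,7-dihydroxy-5-methoxy-1-oxo-1,3-dihydro-2-benzofuran-6-yl]methyl 2-hydroxy-4-methoxy-3,6-dimethylbenzoate | COc1cc(C)c(C(=O)OCc2c(OC)cc3c(c2O)C(=O)O[C@H]3O)c(O)c1C | target

Total step count: 11. Longest linear sequence: 7 steps (steps 1–5, 10, 11).

Steps most likely to fail

Step 10 (key coupling). Oxidative addition into the C6–Br bond, flanked by two oxygen substituents, may be slow, so that protonolysis or decay of the zinc reagent, or erosion of the acylal configuration by zinc halides, could compete. The fallback sets out from 3 and 13 and comes back at 16. The carboxylate of 3 is alkylated with (iodomethyl)tributylstannane (KHCO3, DMF, rt) to give (tributylstannyl)methyl 2-hydroxy-4-methoxy-3,6-dimethylbenzoate F1, an isolable reagent whose C–Sn bond tolerates free phenols. A Stille coupling of F1 with 13 (Pd2(dba)3, XPhos, CuI, dioxane, 80 °C), run without silyl masking, would form the same C6–CH2 bond and give 16.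

Step 11 (enzymatic release of the lactol). The lipase may not accept the hindered (R)-acylal at a useful rate, or the freed lactol may partly epimerise by ring–chain tautomerism during a slow reaction. The fallback sets out from 16 and comes back at 17. The acylal is hydrolysed chemically (1 M HCl, THF/H2O, 25–40 °C; the hindered aroate and the lactone are expected to be inert to dilute acid) to racemic (3,7-dihydroxy-5-methoxy-1-oxo-1,3-dihydro-2-benzofuran-6-yl)methyl 2-hydroxy-4-methoxy-3,6-dimethylbenzoate F2. F2 is then resolved by preparative SFC on a chiral stationary phase (acidic modifier, low temperature), and the (R)-enantiomer is collected as 17.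

Step 9 (acylative dynamic kinetic resolution). Enantioselection may be insufficient, or acylation of the C7 phenol may compete. The fallback sets out from 12 and comes back at 13. Non-selective propanoylation (propanoic anhydride, pyridine, 0 °C) gives racemic 6-bromo-7-hydroxy-5-methoxy-1-oxo-1,3-dihydro-2-benzofuran-3-yl propanoate F3, which is configurationally stable and is resolved by preparative chiral HPLC to give 13. The unwanted enantiomer can be hydrolysed back to 12 with dilute acid and recycled.

Further compounds
F1 | step 10 | (tributylstannyl)methyl 2-hydroxy-4-methoxy-3,6-dimethylbenzoate | CCCC[Sn](CCCC)(CCCC)COC(=O)c1c(C)cc(OC)c(C)c1O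
F2 | step 11 | rac-(3,7-dihydroxy-5-methoxy-1-oxo-1,3-dihydro-2-benzofuran-6-yl)methyl 2-hydroxy-4-methoxy-3,6-dimethylbenzoate | COc1cc(C)c(C(=O)OCc2c(OC)cc3c(c2O)C(=O)OC3O)c(O)c1C
F3 | step 9 | rac-6-bromo-7-hydroxy-5-methoxy-1-oxo-1,3-dihydro-2-benzofuran-3-yl propanoate | COc1cc2c(c(O)c1Br)C(=O)OC2OC(=O)CC
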